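Borregomycin E is cut back to its 6-phenol, and the central benzene ring and the N12 pyrrole ring are then removed together. The N12 indole is 2,3-disubstituted: C11b carries the other indole (C11a) and C4b carries the oxygenated C5 of the central ring (C4b–C5–C6–C6a–C11a–C11b). This is the imprint of an o-alkynylaniline cyclisation whose new C3 is trapped by a tethered electrophile. One pot therefore forms N12–C11b by gold(I) hydroamination and C4b–C5 by acid-induced acetal Friedel–Crafts closure, which aromatises to the phenol. The precursor is a 6-chloro-3-(dimethoxyacetyl)indole whose C2 bears a (2-amino-4-chlorophenyl)ethynyl group, assembled by Sonogashira coupling.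

Key step: step 7

Assumption: the target has no stereocentre and is achiral, so nothing stereochemical has to be set. The one stereocentre on the route (C5 of transient 18) forms as a racemate and is erased by enolisation. Both chlorines sit at C6 of their indole units (C2 and C9 of the indolocarbazole).

Step 1
Reactants: 1 6-chloro-1H-indole
Product: 6 6-chloro-2-iodo-1H-indole, via N-lithioindole 2 (not isolated), via lithium N-carboxylate 3 (not isolated), via C2-lithio N-carboxylate 4 (not isolated), via 2-iodo N-carboxylate 5 (not isolated)
Conditions: n-BuLi, THF, −78 °C; CO2, then removal of excess CO2; t-BuLi, THF, −78 °C; ICH2CH2I, −78 °C to rt; H2O; used promptly, protected from light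
Reagents that add atoms: 1,2-diiodoethane, ICCI
Why: Directed C2 lithiation under transient N-carboxylation, in which the lithium carbamate protects nitrogen and steers tert-butyllithium to C2, 1,2-diiodoethane transfers iodine to the C2 anion, and the carbamic acid decarboxylates on aqueous work-up, while the aryl chloride should be inert to alkyllithiums at −78 °C.

Step 2
Reactants: 7 methyl 2,2-dimethoxyacetate
Product: 8 potassium 2,2-dimethoxyacetate
Conditions: KOH (0.98 equiv), MeOH, rt; concentrate; dry in vacuo
Reagents that add atoms: potassium hydroxide, [K+].[OH-]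
Why: Ester saponification, which leaves the base-stable dimethyl acetal untouched and delivers a dry carboxylate salt free of acid.

Step 3
Reactants: 6 6-chloro-2-iodo-1H-indole; 8 potassium 2,2-dimethoxyacetate
Product: 11 1-(6-chloro-2-iodo-1H-indol-3-yl)-2,2-dimethoxyethanone, via dimethoxyacetyl chloride 9 (not isolated), via indolylzinc chloride 10 (not isolated)
Conditions: 8 (slight excess), (COCl)2, cat. DMF, CH2Cl2, 0 °C to rt, filtered solution of 9; separately 6, ZnCl2, MeMgBr (1.0 equiv), CH2Cl2/Et2O, 0 °C to rt; add 9, 0 °C to rt; aq NaHCO3
Reagents that add atoms: none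
Why: Friedel–Crafts-type C3 acylation of an N-zincated indole by an acid chloride (the zinc variant of the indole Grignard acylation) needs no strong Lewis or protic acid, so the acetal and the C2 iodide should survive, and making the acid chloride from the potassium salt with oxalyl chloride avoids HCl.

Step 4
Reactants: 12 5-chloro-2-iodoaniline; 13 trimethylsilylacetylene
Product: 14 5-chloro-2-[(trimethylsilyl)ethynyl]aniline
Conditions: PdCl2(PPh3)2 (2 mol%), CuI (4 mol%), Et3N, THF, rt
Reagents that add atoms: none
Why: Sonogashira coupling, which should occur only at the C–I bond because aryl chlorides do not undergo oxidative addition under these conditions and free anilines are tolerated.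

Step 5
Reactants: 14 5-chloro-2-[(trimethylsilyl)ethynyl]aniline
Product: 15 5-chloro-2-ethynylaniline
Conditions: K2CO3 (cat.), MeOH, rt
Reagents that add atoms: none
Why: Carbonate-catalysed methanolysis of the alkynyl C–Si bond (protodesilylation) leaves the aniline and the aryl chloride alone.

Step 6
Reactants: 11 1-(6-chloro-2-iodo-1H-indol-3-yl)-2,2-dimethoxyethanone; 15 5-chloro-2-ethynylaniline
Product: 16 1-[2-[(2-amino-4-chlorophenyl)ethynyl]-6-chloro-1H-indol-3-yl]-2,2-dimethoxyethanone
Conditions: PdCl2(PPh3)2 (3 mol%), CuI (5 mol%), Et3N, THF, rt, degassed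
Reagents that add atoms: none
Why: Sonogashira coupling, in which the C2 iodide is activated as a vinylogous acyl iodide by the 3-acyl group, so oxidative addition should be fast at room temperature, below the temperature at which copper or palladium would cyclise the o-alkynylaniline, and both aryl chlorides should stay intact.

Step 7
Reactants: 16 1-[2-[(2-amino-4-chlorophenyl)ethynyl]-6-chloro-1H-indol-3-yl]-2,2-dimethoxyethanone
Product: 19 2,9-dichloro-5-methoxy-11,12-dihydroindolo[2,3-a]carbazol-6-ol, via biindolyl keto-acetal 17 (not isolated), via 5H-keto tautomer 18 (not isolated)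
Conditions: Ph3PAuNTf2 (5 mol%), DCE (0.02 M), rt to 50 °C, Ar; then anhydrous MsOH (5 equiv), 70 °C
Reagents that add atoms: none
Why: Cationic gold(I) π-activates the alkyne, the aniline nitrogen adds anti to the alkyne carbon attached to indole C2 in a 5-endo-dig closure that forms N12–C11b and the pyrrole ring, and protodeauration gives the 2,2'-biindole 17 with an unsubstituted C3'. Anhydrous methanesulfonic acid then ionises the dimethyl acetal to an oxocarbenium ion, which C4b (C3' of the new indole) attacks in a six-membered Friedel–Crafts closure (6-exo-trig at the oxocarbenium carbon) that forms C4b–C5 and the central ring, after which proton loss gives α-methoxy ketone 18 and its enolisation gives phenol 19 with release of one methanol. The closest known reaction types are the gold-catalysed hydroamination of 2-alkynylanilines to 2-substituted indoles and the acid-mediated acetal annulation of 2,2'-biindoles to indolocarbazoles, run here one after the other in one flask. Two selectivities are needed: nitrogen must beat the ketone oxygen for the activated alkyne, which the substrate secures because the oxygen adduct is a pyrylium-type cation with no proton to lose and so reverts while the nitrogen adduct is drained by protodeauration, and C3' must beat N1' for the oxocarbenium ion, which is secured because a neutral indole in acid reacts as an enamine through C3 and only the carbon adduct is made irreversible by aromatisation. Water is excluded so that the acetal is not hydrolysed and the C5 methoxy group is kept, and no stereocentre persists because the one in 18 is erased on enolisation.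

Step 8
Reactants: 19 2,9-dichloro-5-methoxy-11,12-dihydroindolo[2,3-a]carbazol-6-ol
Product: 20 borregomycin E (2,9-dichloro-5,6-dimethoxy-11,12-dihydroindolo[2,3-a]carbazole)
Conditions: MeI (1.2 equiv), K2CO3, acetone, rt, Ar
Reagents that add atoms: iodomethane, CI
Why: Williamson O-methylation, in which carbonate deprotonates the phenol but not the far less acidic indole N–H groups, so alkylation should stop at oxygen.

Compound list
1 | 6-chloro-1H-indole | Clc1ccc2cc[nH]c2c1 | starting material
2 | lithium 6-chloroindol-1-ide | [Li+].Clc1ccc2cc[n-]c2c1 | intermediate (not isolated)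
3 | lithium 6-chloroindole-1-carboxylate | [Li+].[O-]C(=O)n1ccc2ccc(Cl)cc21 | intermediate (not isolated)
4 | lithium 6-chloro-2-lithioindole-1-carboxylate | [Li+].[O-]C(=O)n1c([Li])cc2ccc(Cl)cc21 | intermediate (not isolated)
5 | lithium 6-chloro-2-iodoindole-1-carboxylate | [Li+].[O-]C(=O)n1c(I)cc2ccc(Cl)cc21 | intermediate (not isolated)
6 | 6-chloro-2-iodo-1H-indole | Clc1ccc2cc(I)[nH]c2c1 | intermediate
7 | methyl 2,2-dimethoxyacetate | COC(OC)C(=O)OC | starting material
8 | potassium 2,2-dimethoxyacetate | [K+].COC(OC)C(=O)[O-] | intermediate
9 | 2,2-dimethoxyacetyl chloride | COC(OC)C(Cl)=O | intermediate (not isolated)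
10 | (6-chloro-2-iodoindol-1-yl)zinc chloride | Cl[Zn]n1c(I)cc2ccc(Cl)cc21 | intermediate (not isolated)
11 | 1-(6-chloro-2-iodo-1H-indol-3-yl)-2,2-dimethoxyethanone | COC(OC)C(=O)c1c(I)[nH]c2cc(Cl)ccc12 | intermediate
12 | 5-chloro-2-iodoaniline | Nc1cc(Cl)ccc1I | starting material
13 | trimethylsilylacetylene | C#C[Si](C)(C)C | starting material
14 | 5-chloro-2-[(trimethylsilyl)ethynyl]aniline | Nc1cc(Cl)ccc1C#C[Si](C)(C)C | intermediate
15 | 5-chloro-2-ethynylaniline | Nc1cc(Cl)ccc1C#C | intermediate
16 | 1-[2-[(2-amino-4-chlorophenyl)ethynyl]-6-chloro-1H-indol-3-yl]-2,2-dimethoxyethanone | COC(OC)C(=O)c1c(C#Cc2ccc(Cl)cc2N)[nH]c2cc(Cl)ccc12 | intermediate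
17 | 1-(6,6'-dichloro-1H,1'H-[2,2'-biindol]-3-yl)-2,2-dimethoxyethanone | COC(OC)C(=O)c1c(-c2cc3ccc(Cl)cc3[nH]2)[nH]c2cc(Cl)ccc12 | intermediate (not isolated)
18 | 2,9-dichloro-5-methoxy-11,12-dihydroindolo[2,3-a]carbazol-6(5H)-one (racemic, transient) | COC1C(=O)c2c3ccc(Cl)cc3[nH]c2-c2[nH]c3cc(Cl)ccc3c12 | intermediate (not isolated)
19 | 2,9-dichloro-5-methoxy-11,12-dihydroindolo[2,3-a]carbazol-6-ol | COc1c(O)c2c3ccc(Cl)cc3[nH]c2c2[nH]c3cc(Cl)ccc3c12 | intermediate
20 | borregomycin E (2,9-dichloro-5,6-dimethoxy-11,12-dihydroindolo[2,3-a]carbazole) | COc1c(OC)c2c3ccc(Cl)cc3[nH]c2c2[nH]c3cc(Cl)ccc3c12 | target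

Total step count: 8
Longest linear sequence: 5 steps (steps 1, 3, 6, 7, 8)

Steps most likely to fail

Step 7. The ketone oxygen may compete with the aniline nitrogen for the gold-activated alkyne. Ionisation of the acetal beside the carbonyl may also be so slow that intermolecular condensation overtakes ring closure. The fallback sets out from 15 and returns at 20, building the central ring by double acylation of a symmetric biindole. Glaser–Hay coupling of 15 (CuCl, TMEDA, O2, acetone, rt) should give 2,2'-(buta-1,3-diyne-1,4-diyl)bis(5-chloroaniline) F1. KOt-Bu in NMP at rt should then close both pyrrole rings by anionic 5-endo-dig hydroamination to 6,6'-dichloro-1H,1'H-2,2'-biindole F2. Oxalyl chloride in THF (0 °C to rt) should acylate C3 and then C3' to give 2,9-dichloro-11,12-dihydroindolo[2,3-a]carbazole-5,6-dione F3. Reduction with Na2S2O4 in THF/water should give 2,9-dichloro-11,12-dihydroindolo[2,3-a]carbazole-5,6-diol F4, which is methylated on both oxygens with MeI and K2CO3 in acetone under argon to give 20.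

Step 3. The acetal-bearing acid chloride may decompose, the acetal may be opened at zinc before C3 acylation, or acylation may go to nitrogen. The fallback sets out from 6 and returns at 11, introducing the acetal only after a robust acylation. Friedel–Crafts acetylation of 6 with acetyl chloride and Et2AlCl in CH2Cl2 at 0 °C should give 1-(6-chloro-2-iodo-1H-indol-3-yl)ethanone F5. Riley oxidation (SeO2, dioxane/water, 90 °C) should give 2-(6-chloro-2-iodo-1H-indol-3-yl)-2-oxoacetaldehyde F6, handled as its hydrate. Acetalisation with MeOH, HC(OMe)3 and catalytic TsOH should convert only the aldehyde, since the ketone is a deactivated vinylogous amide, and give 11.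

Step 1. tert-Butyllithium may metalate next to chlorine or exchange it, or the unprotected iodoindole may degrade during work-up. The fallback sets out from 1 and returns at 6, using an isolable carbamate and an amide base. Boc2O and DMAP in MeCN should give tert-butyl 6-chloroindole-1-carboxylate F7. LDA in THF at −78 °C followed by I2 should give tert-butyl 6-chloro-2-iodoindole-1-carboxylate F8, a storable form of the iodide. K2CO3 in MeOH at rt removes the carbamate just before use to give 6.

Further compounds
F1 | step 7 | 2,2'-(buta-1,3-diyne-1,4-diyl)bis(5-chloroaniline) | Nc1cc(Cl)ccc1C#CC#Cc1ccc(Cl)cc1N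
F2 | step 7 | 6,6'-dichloro-1H,1'H-2,2'-biindole | Clc1ccc2cc(-c3cc4ccc(Cl)cc4[nH]3)[nH]c2c1
F3 | step 7 | 2,9-dichloro-11,12-dihydroindolo[2,3-a]carbazole-5,6-dione | O=C1C(=O)c2c3ccc(Cl)cc3[nH]c2-c2[nH]c3cc(Cl)ccc3c12
F4 | step 7 | 2,9-dichloro-11,12-dihydroindolo[2,3-a]carbazole-5,6-diol | Oc1c(O)c2c3ccc(Cl)cc3[nH]c2c2[nH]c3cc(Cl)ccc3c12
F5 | step 3 | 1-(6-chloro-2-iodo-1H-indol-3-yl)ethanone | CC(=O)c1c(I)[nH]c2cc(Cl)ccc12
F6 | step 3 | 2-(6-chloro-2-iodo-1H-indol-3-yl)-2-oxoacetaldehyde | O=CC(=O)c1c(I)[nH]c2cc(Cl)ccc12
F7 | step 1 | tert-butyl 6-chloroindole-1-carboxylate | CC(C)(C)OC(=O)n1ccc2ccc(Cl)cc21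
F8 | step 1 | tert-butyl 6-chloro-2-iodoindole-1-carboxylate | CC(C)(C)OC(=O)n1c(I)cc2ccc(Cl)cc21
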